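The synthesis rests on disconnecting the C9–C10 bond of ring B. Ring A, which carries oxygen on C1, methyl on C10 and the ester carbon on C4, is recognised as a 4-hydroxy-3-methylbenzoate whose methyl-bearing ortho carbon C10 is nucleophilic, while C17–C8–C9 is a 2-substituted allyl unit. One palladium-catalysed, ligand-controlled dearomative allylic alkylation should close ring B, create quaternary C10 and tertiary C9, leave the C8=C17 methylene and deliver a dienone whose C4=C5 enoate is ready for reductive methylation. The precursor is this phenol carrying on C5 a two-carbon tether to a (Z)-trisubstituted allylic methyl carbonate with a silyl-protected C12 hydroxyl.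

Key step: step 9

Remark 1: C-locants (C1–C20) are labdane locants of the target and are used for all intermediates; compound names use naphthalene locants.
Remark 2 (chemistry): C9 and C17 are both bonded to C8, so closure through either allyl terminus gives a six-membered ring; attack at C9 is therefore not imposed by ring size, is sought through the Z-olefin (C11 anti in the allyl complex) and the ligand, and is the main risk of step 9.
Remark 3 (assumption): the (R,R)-ligand is taken to give the (9R,10S) dienone; if the sense of induction proves opposite, the (S,S)-ligand is used.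

Step 1
Reactants: 1 methyl 2,4-dihydroxy-3-methylbenzoate
Product: 2 methyl 2-hydroxy-4-[(4-methoxybenzyl)oxy]-3-methylbenzoate
Conditions: PMBCl, K2CO3, DMF, rt
Reagents that add atoms: 4-methoxybenzyl chloride, COc1ccc(CCl)cc1
Why: Williamson etherification should occur at the hydroxyl para to the ester (the future C1 oxygen), because the ortho hydroxyl is held in a hydrogen bond to the ester carbonyl and is far less nucleophilic.

Step 2
Reactants: 2 methyl 2-hydroxy-4-[(4-methoxybenzyl)oxy]-3-methylbenzoate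
Product: 3 methyl 4-[(4-methoxybenzyl)oxy]-3-methyl-2-{[(trifluoromethyl)sulfonyl]oxy}benzoate
Conditions: Tf2O, pyridine, CH2Cl2, 0 °C → rt
Reagents that add atoms: trifluoromethanesulfonic anhydride, O=S(=O)(OS(=O)(=O)C(F)(F)F)C(F)(F)F
Why: O-sulfonylation of the remaining chelated phenol should give an aryl triflate at the future C5 that the ortho ester activates for oxidative addition.

Step 3
Reactants: 3 methyl 4-[(4-methoxybenzyl)oxy]-3-methyl-2-{[(trifluoromethyl)sulfonyl]oxy}benzoate
Product: 4 methyl 2-ethenyl-4-[(4-methoxybenzyl)oxy]-3-methylbenzoate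
Conditions: tributyl(vinyl)stannane, Pd(PPh3)4 (cat.), LiCl, 1,4-dioxane, 100 °C
Reagents that add atoms: tributyl(vinyl)stannane, C=C[Sn](CCCC)(CCCC)CCCC
Why: Stille coupling of the aryl triflate with the vinylstannane in the presence of LiCl should install C6 and C7 as a vinyl group under neutral conditions that spare the ester and the PMB ether.

Step 4
Reactants: 5 tert-butyl(but-3-yn-1-yloxy)dimethylsilane
Product: 7 5-[(tert-butyldimethylsilyl)oxy]pent-2-yn-1-ol, via lithium acetylide 6 (not isolated)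
Conditions: n-BuLi, THF, −78 °C; (CH2O)n, −78 °C → rt; H2O
Reagents that add atoms: paraformaldehyde (formaldehyde), C=O
Why: Deprotonation of the terminal alkyne and addition of the acetylide to formaldehyde should bring in C17 as a propargylic alcohol.

Step 5
Reactants: 7 5-[(tert-butyldimethylsilyl)oxy]pent-2-yn-1-ol
Product: 9 (2E)-5-[(tert-butyldimethylsilyl)oxy]-2-iodopent-2-en-1-ol, via vinylstannane 8 (not isolated)
Conditions: Bu3SnH, PdCl2(PPh3)2 (cat.), THF, 0 °C → rt; then I2, CH2Cl2, 0 °C
Reagents that add atoms: iodine, II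
Why: Palladium-catalysed syn-hydrostannation should place tin on the alkyne carbon next to the propargylic hydroxyl (C8) and hydrogen on C9, and iododestannylation with retention then fixes the geometry in which C17 and C11 are cis.

Step 6
Reactants: 4 methyl 2-ethenyl-4-[(4-methoxybenzyl)oxy]-3-methylbenzoate; 9 (2E)-5-[(tert-butyldimethylsilyl)oxy]-2-iodopent-2-en-1-ol
Product: 11 methyl 2-[(3Z)-6-[(tert-butyldimethylsilyl)oxy]-3-(hydroxymethyl)hex-3-en-1-yl]-4-[(4-methoxybenzyl)oxy]-3-methylbenzoate, via alkylborane 10 (not isolated)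
Conditions: 9-BBN, THF, 0 → 50 °C; then 9, PdCl2(dppf)·CH2Cl2 (cat.), AsPh3 (cat.), Cs2CO3, DMF/H2O, rt
Reagents that add atoms: none
Why: Anti-Markovnikov hydroboration of the styrene followed by B-alkyl Suzuki–Miyaura coupling with the vinyl iodide should form the C7–C8 bond with retention of olefin geometry and so give the (Z)-trisubstituted allylic alcohol.

Step 7
Reactants: 11 methyl 2-[(3Z)-6-[(tert-butyldimethylsilyl)oxy]-3-(hydroxymethyl)hex-3-en-1-yl]-4-[(4-methoxybenzyl)oxy]-3-methylbenzoate
Product: 12 methyl 2-[(3Z)-6-[(tert-butyldimethylsilyl)oxy]-3-{[(methoxycarbonyl)oxy]methyl}hex-3-en-1-yl]-4-[(4-methoxybenzyl)oxy]-3-methylbenzoate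
Conditions: ClCO2Me, pyridine, CH2Cl2, 0 °C
Reagents that add atoms: methyl chloroformate, COC(=O)Cl
Why: Acylation of the primary allylic alcohol should give the methyl carbonate, a leaving group that releases its own base (methoxide) on ionisation.

Step 8
Reactants: 12 methyl 2-[(3Z)-6-[(tert-butyldimethylsilyl)oxy]-3-{[(methoxycarbonyl)oxy]methyl}hex-3-en-1-yl]-4-[(4-methoxybenzyl)oxy]-3-methylbenzoate
Product: 13 methyl 2-[(3Z)-6-[(tert-butyldimethylsilyl)oxy]-3-{[(methoxycarbonyl)oxy]methyl}hex-3-en-1-yl]-4-hydroxy-3-methylbenzoate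
Conditions: DDQ, CH2Cl2/pH 7 buffer, 0 °C → rt
Reagents that add atoms: none
Why: Oxidative cleavage of the PMB ether with DDQ should free the phenol under neutral conditions that leave the allylic carbonate, the silyl ether and the olefin geometry untouched.

Step 9
Reactants: 13 methyl 2-[(3Z)-6-[(tert-butyldimethylsilyl)oxy]-3-{[(methoxycarbonyl)oxy]methyl}hex-3-en-1-yl]-4-hydroxy-3-methylbenzoate
Product: 14 methyl (4aS,5R)-5-{2-[(tert-butyldimethylsilyl)oxy]ethyl}-4a-methyl-6-methylidene-4-oxo-4,4a,5,6,7,8-hexahydronaphthalene-1-carboxylate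
Conditions: Pd2(dba)3·CHCl3 (cat.), (R,R)-DACH-phenyl Trost ligand (cat.), CH2Cl2 (high dilution), rt
Reagents that add atoms: none
Why: Zerovalent palladium should ionise the primary allylic carbonate with loss of CO2 to a 1,2-disubstituted π-allyl complex (C17–C8–C9, with C11 anti because the olefin is Z), and the methoxide set free deprotonates the phenol. The phenolate then attacks C9 through C10 on the allyl face opposite to palladium, a Tsuji–Trost dearomative allylic alkylation whose closest known type is the palladium-catalysed intramolecular dearomatisation of phenols and naphthols carrying allylic carbonates under diamine-derived bisphosphine ligands. Ring B closes in a 6-exo mode with respect to the C8=C17 bond that is left behind. C9 is set by the allyl face that carries palladium in the reacting complex, the two faces exchanging through the σ-allyl at unsubstituted C17 so that the ligand selects one, and C10 is set by the phenolate face, a chair-like transition state in which the anti C11 chain becomes equatorial placing C11 cis to the C10 methyl. The step needs C9 over C17, which would close an isomeric six-membered ring, and this rests on the ligand class that sends phenol and quaternary-carbon nucleophiles to the substituted terminus of 2-alkylcrotyl and prenyl complexes and on capture of the anti complex before it isomerises. It also needs C10 over C4 and over oxygen: C4 carries the conjugated ester and is the poorer nucleophile, and O-closure would need an eight- or nine-membered ring.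

Step 10
Reactants: 14 methyl (4aS,5R)-5-{2-[(tert-butyldimethylsilyl)oxy]ethyl}-4a-methyl-6-methylidene-4-oxo-4,4a,5,6,7,8-hexahydronaphthalene-1-carboxylate
Product: 15 methyl (4aS,5R)-5-{2-[(tert-butyldimethylsilyl)oxy]ethyl}-4a-methyl-6-methylidene-4-oxo-2,3,4,4a,5,6,7,8-octahydronaphthalene-1-carboxylate
Conditions: [(Ph3P)CuH]6, H2O, toluene, rt
Reagents that add atoms: none
Why: Copper hydride conjugate reduction should deliver hydride to C3, the only unsubstituted β-position of the dienone, leaving the tetrasubstituted C4=C5 enoate and the isolated C8=C17 olefin untouched and creating no stereocentre.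

Step 11
Reactants: 15 methyl (4aS,5R)-5-{2-[(tert-butyldimethylsilyl)oxy]ethyl}-4a-methyl-6-methylidene-4-oxo-2,3,4,4a,5,6,7,8-octahydronaphthalene-1-carboxylate
Product: 16 methyl (4S,4aS,5R)-5-{2-[(tert-butyldimethylsilyl)oxy]ethyl}-4-hydroxy-4a-methyl-6-methylidene-2,3,4,4a,5,6,7,8-octahydronaphthalene-1-carboxylate
Conditions: NaBH4, MeOH, 0 °C
Reagents that add atoms: none
Why: Borohydride reduction should attack the C1 ketone from the face opposite the angular C10 methyl (as in Wieland–Miescher ketone) to give the equatorial alcohol cis to that methyl, and removing the ketone here prevents a ketone enolate from being methylated at C2 in the next step.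

Step 12
Reactants: 16 methyl (4S,4aS,5R)-5-{2-[(tert-butyldimethylsilyl)oxy]ethyl}-4-hydroxy-4a-methyl-6-methylidene-2,3,4,4a,5,6,7,8-octahydronaphthalene-1-carboxylate
Product: 18 methyl (1R,4S,4aS,5R,8aS)-5-{2-[(tert-butyldimethylsilyl)oxy]ethyl}-4-hydroxy-1,4a-dimethyl-6-methylidenedecahydronaphthalene-1-carboxylate, via dilithium alkoxide enolate 17 (not isolated)
Conditions: Li, NH3(l)/THF, −78 °C; isoprene; MeI, −78 → −33 °C; NH4Cl
Reagents that add atoms: iodomethane, CI
Why: Dissolving-metal reductive alkylation of the unsaturated ester should protonate C5 axially to give the trans ring fusion and methylate the exocyclic ester enolate from the equatorial face away from the axial C10 methyl, leaving the C4 ester axial and cis to that methyl.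

Step 13
Reactants: 18 methyl (1R,4S,4aS,5R,8aS)-5-{2-[(tert-butyldimethylsilyl)oxy]ethyl}-4-hydroxy-1,4a-dimethyl-6-methylidenedecahydronaphthalene-1-carboxylate
Product: 19 methyl (1R,4S,4aS,5R,8aS)-4-(acetyloxy)-5-{2-[(tert-butyldimethylsilyl)oxy]ethyl}-1,4a-dimethyl-6-methylidenedecahydronaphthalene-1-carboxylate
Conditions: Ac2O, DMAP (cat.), pyridine, rt
Reagents that add atoms: acetic anhydride, CC(=O)OC(C)=O
Why: DMAP-catalysed acylation should acetylate the only free hydroxyl (C1) with retention of configuration.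

Step 14
Reactants: 19 methyl (1R,4S,4aS,5R,8aS)-4-(acetyloxy)-5-{2-[(tert-butyldimethylsilyl)oxy]ethyl}-1,4a-dimethyl-6-methylidenedecahydronaphthalene-1-carboxylate
Product: 20 methyl (1R,4S,4aS,5R,8aS)-4-(acetyloxy)-5-(2-hydroxyethyl)-1,4a-dimethyl-6-methylidenedecahydronaphthalene-1-carboxylate
Conditions: HF·pyridine, pyridine, THF, 0 °C → rt
Reagents that add atoms: none
Why: Buffered fluoride desilylation should free the primary C12 alcohol without touching the acetate, the methyl ester or the exocyclic olefin.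

Step 15
Reactants: 20 methyl (1R,4S,4aS,5R,8aS)-4-(acetyloxy)-5-(2-hydroxyethyl)-1,4a-dimethyl-6-methylidenedecahydronaphthalene-1-carboxylate
Product: 21 methyl (1R,4S,4aS,5R,8aS)-4-(acetyloxy)-1,4a-dimethyl-6-methylidene-5-(2-oxoethyl)decahydronaphthalene-1-carboxylate
Conditions: Dess–Martin periodinane, pyridine, CH2Cl2, 0 °C → rt
Reagents that add atoms: none
Why: Dess–Martin oxidation should give the C12 aldehyde under buffered, non-epimerising conditions (C11 carries no stereocentre).

Step 16
Reactants: 21 methyl (1R,4S,4aS,5R,8aS)-4-(acetyloxy)-1,4a-dimethyl-6-methylidene-5-(2-oxoethyl)decahydronaphthalene-1-carboxylate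
Product: 22 methyl (1R,4S,4aS,5R,8aS)-4-(acetyloxy)-1,4a-dimethyl-5-[(2E)-3-methyl-4-oxobut-2-en-1-yl]-6-methylidenedecahydronaphthalene-1-carboxylate
Conditions: Ph3P=C(CH3)CHO, toluene, 90 °C
Reagents that add atoms: 2-(triphenylphosphoranylidene)propanal, CC(C=O)=P(c1ccccc1)(c1ccccc1)c1ccccc1
Why: Wittig olefination with the stabilised ylide should form C12=C13 with E geometry (formyl group trans to C11).

Step 17
Reactants: 22 methyl (1R,4S,4aS,5R,8aS)-4-(acetyloxy)-1,4a-dimethyl-5-[(2E)-3-methyl-4-oxobut-2-en-1-yl]-6-methylidenedecahydronaphthalene-1-carboxylate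
Product: 23 methyl (1R,4S,4aS,5R,8aS)-4-(acetyloxy)-1,4a-dimethyl-6-methylidene-5-[(2E)-3-methylpenta-2,4-dien-1-yl]decahydronaphthalene-1-carboxylate
Conditions: Ph3PCH3Br, KN(SiMe3)2, THF, 0 °C; then 22, −78 → 0 °C
Reagents that add atoms: methyltriphenylphosphonium bromide, [Br-].C[P+](c1ccccc1)(c1ccccc1)c1ccccc1
Why: Wittig methylenation of the enal at low temperature should complete the (12E)-diene, the aldehyde reacting far faster than the acetate or the hindered methyl ester.

Compound list
1 | methyl 2,4-dihydroxy-3-methylbenzoate | COC(=O)c1ccc(O)c(C)c1O | starting material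
2 | methyl 2-hydroxy-4-[(4-methoxybenzyl)oxy]-3-methylbenzoate | COC(=O)c1ccc(OCc2ccc(OC)cc2)c(C)c1O | intermediate
3 | methyl 4-[(4-methoxybenzyl)oxy]-3-methyl-2-{[(trifluoromethyl)sulfonyl]oxy}benzoate | COC(=O)c1ccc(OCc2ccc(OC)cc2)c(C)c1OS(=O)(=O)C(F)(F)F | intermediate
4 | methyl 2-ethenyl-4-[(4-methoxybenzyl)oxy]-3-methylbenzoate | COC(=O)c1ccc(OCc2ccc(OC)cc2)c(C)c1C=C | intermediate
5 | tert-butyl(but-3-yn-1-yloxy)dimethylsilane | C#CCCO[Si](C)(C)C(C)(C)C | starting material
6 | {4-[(tert-butyldimethylsilyl)oxy]but-1-yn-1-yl}lithium | [Li+].[C-]#CCCO[Si](C)(C)C(C)(C)C | intermediate (not isolated)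
7 | 5-[(tert-butyldimethylsilyl)oxy]pent-2-yn-1-ol | OCC#CCCO[Si](C)(C)C(C)(C)C | intermediate
8 | (2E)-5-[(tert-butyldimethylsilyl)oxy]-2-(tributylstannyl)pent-2-en-1-ol | OC/C(=C\CCO[Si](C)(C)C(C)(C)C)[Sn](CCCC)(CCCC)CCCC | intermediate (not isolated)
9 | (2E)-5-[(tert-butyldimethylsilyl)oxy]-2-iodopent-2-en-1-ol | OC/C(I)=C\CCO[Si](C)(C)C(C)(C)C | intermediate
10 | methyl 2-[2-(9-borabicyclo[3.3.1]nonan-9-yl)ethyl]-4-[(4-methoxybenzyl)oxy]-3-methylbenzoate | COC(=O)c1ccc(OCc2ccc(OC)cc2)c(C)c1CCB1C2CCCC1CCC2 | intermediate (not isolated)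
11 | methyl 2-[(3Z)-6-[(tert-butyldimethylsilyl)oxy]-3-(hydroxymethyl)hex-3-en-1-yl]-4-[(4-methoxybenzyl)oxy]-3-methylbenzoate | COC(=O)c1ccc(OCc2ccc(OC)cc2)c(C)c1CC/C(CO)=C/CCO[Si](C)(C)C(C)(C)C | intermediate
12 | methyl 2-[(3Z)-6-[(tert-butyldimethylsilyl)oxy]-3-{[(methoxycarbonyl)oxy]methyl}hex-3-en-1-yl]-4-[(4-methoxybenzyl)oxy]-3-methylbenzoate | COC(=O)c1ccc(OCc2ccc(OC)cc2)c(C)c1CC/C(COC(=O)OC)=C/CCO[Si](C)(C)C(C)(C)C | intermediate
13 | methyl 2-[(3Z)-6-[(tert-butyldimethylsilyl)oxy]-3-{[(methoxycarbonyl)oxy]methyl}hex-3-en-1-yl]-4-hydroxy-3-methylbenzoate | COC(=O)c1ccc(O)c(C)c1CC/C(COC(=O)OC)=C/CCO[Si](C)(C)C(C)(C)C | intermediate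
14 | methyl (4aS,5R)-5-{2-[(tert-butyldimethylsilyl)oxy]ethyl}-4a-methyl-6-methylidene-4-oxo-4,4a,5,6,7,8-hexahydronaphthalene-1-carboxylate | CC(C)(C)[Si](C)(C)OCC[C@@H]1C(=C)CCC2=C(C(=O)OC)C=CC(=O)[C@@]12C | intermediate
15 | methyl (4aS,5R)-5-{2-[(tert-butyldimethylsilyl)oxy]ethyl}-4a-methyl-6-methylidene-4-oxo-2,3,4,4a,5,6,7,8-octahydronaphthalene-1-carboxylate | CC(C)(C)[Si](C)(C)OCC[C@@H]1C(=C)CCC2=C(C(=O)OC)CCC(=O)[C@@]12C | intermediate
16 | methyl (4S,4aS,5R)-5-{2-[(tert-butyldimethylsilyl)oxy]ethyl}-4-hydroxy-4a-methyl-6-methylidene-2,3,4,4a,5,6,7,8-octahydronaphthalene-1-carboxylate | CC(C)(C)[Si](C)(C)OCC[C@@H]1C(=C)CCC2=C(C(=O)OC)CC[C@H](O)[C@@]12C | intermediate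
17 | dilithium alkoxide ester enolate of the C5-protonated reduction product of 16 (trans-fused; C1, C5, C9, C10 as in 18) | [Li+].[Li+].CC(C)(C)[Si](C)(C)OCC[C@@H]1C(=C)CC[C@H]2[C@@]1(C)[C@@H]([O-])CCC2=C([O-])OC | intermediate (not isolated)
18 | methyl (1R,4S,4aS,5R,8aS)-5-{2-[(tert-butyldimethylsilyl)oxy]ethyl}-4-hydroxy-1,4a-dimethyl-6-methylidenedecahydronaphthalene-1-carboxylate | CC(C)(C)[Si](C)(C)OCC[C@@H]1C(=C)CC[C@H]2[C@@]1(C)[C@@H](O)CC[C@@]2(C)C(=O)OC | intermediate
19 | methyl (1R,4S,4aS,5R,8aS)-4-(acetyloxy)-5-{2-[(tert-butyldimethylsilyl)oxy]ethyl}-1,4a-dimethyl-6-methylidenedecahydronaphthalene-1-carboxylate | CC(C)(C)[Si](C)(C)OCC[C@@H]1C(=C)CC[C@H]2[C@@]1(C)[C@@H](OC(C)=O)CC[C@@]2(C)C(=O)OC | intermediate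
20 | methyl (1R,4S,4aS,5R,8aS)-4-(acetyloxy)-5-(2-hydroxyethyl)-1,4a-dimethyl-6-methylidenedecahydronaphthalene-1-carboxylate | OCC[C@@H]1C(=C)CC[C@H]2[C@@]1(C)[C@@H](OC(C)=O)CC[C@@]2(C)C(=O)OC | intermediate
21 | methyl (1R,4S,4aS,5R,8aS)-4-(acetyloxy)-1,4a-dimethyl-6-methylidene-5-(2-oxoethyl)decahydronaphthalene-1-carboxylate | O=CC[C@@H]1C(=C)CC[C@H]2[C@@]1(C)[C@@H](OC(C)=O)CC[C@@]2(C)C(=O)OC | intermediate
22 | methyl (1R,4S,4aS,5R,8aS)-4-(acetyloxy)-1,4a-dimethyl-5-[(2E)-3-methyl-4-oxobut-2-en-1-yl]-6-methylidenedecahydronaphthalene-1-carboxylate | O=C/C(C)=C/C[C@@H]1C(=C)CC[C@H]2[C@@]1(C)[C@@H](OC(C)=O)CC[C@@]2(C)C(=O)OC | intermediate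
23 | methyl (1R,4S,4aS,5R,8aS)-4-(acetyloxy)-1,4a-dimethyl-6-methylidene-5-[(2E)-3-methylpenta-2,4-dien-1-yl]decahydronaphthalene-1-carboxylate (labdane locants: 1S,4R,5S,9R,10S,12E) | C=C/C(C)=C/C[C@@H]1C(=C)CC[C@H]2[C@@]1(C)[C@@H](OC(C)=O)CC[C@@]2(C)C(=O)OC | target

Total step count: 17. Longest linear sequence: 15 steps (steps 1–3 and 6–17, from compound 1).

Steps most likely to fail

Step 9. The phenolate may close through the unsubstituted allyl terminus C17 (or through C4) faster than through C9, or the ligand may separate the two allyl faces poorly. The fallback blocks C17 with silicon and transfers chirality from a carbinol; it sets out from triflate 3 and returns at dienone 14. Negishi coupling of 3 with [4-(trimethylsilyl)but-3-yn-1-yl]zinc bromide (Pd(OAc)2, SPhos, THF) should give methyl 4-[(4-methoxybenzyl)oxy]-3-methyl-2-[4-(trimethylsilyl)but-3-yn-1-yl]benzoate F1. Nickel-catalysed asymmetric reductive coupling of the alkyne with 3-[(tert-butyldimethylsilyl)oxy]propanal (Ni(cod)2, one enantiomer of neomenthyldiphenylphosphine chosen for the R carbinol, Et3B) forms C8–C9 at the alkyne carbon remote from silicon and should give methyl 2-[(3E,4R)-6-[(tert-butyldimethylsilyl)oxy]-4-hydroxy-3-[(trimethylsilyl)methylidene]hexyl]-4-[(4-methoxybenzyl)oxy]-3-methylbenzoate F2. Methyl chloroformate and pyridine convert it into the C9 methyl carbonate of F2 F3, and DDQ frees the phenol of F3 F4. With Pd(PPh3)4 the silicon on C17 directs the phenolate to the remote terminus C9, and double inversion carries the carbinol configuration into C9, to give the 17-(trimethylsilyl) derivative of 14 F5. Protodesilylation (CF3CO2H, CH2Cl2, 0 °C) by ipso protonation at C17 then returns to 14.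

Step 12. The one-pot trapping may lose control: incomplete or unselective C-methylation in ammonia, O-methylation of the C1 alkoxide, or over-reduction of the ester. The fallback separates reduction from alkylation; it sets out from 16 and returns at 18. Li in NH3/THF followed by an NH4Cl quench should give the trans-fused saturated ester, the 4-desmethyl analogue of 18 F6 (C4 epimers). Deprotonation with LiN(i-Pr)2 in THF/DMPU at −78 °C to the alkoxide ester enolate and methylation with MeI, again from the equatorial face, should then give 18.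

Step 5. Hydrostannation may distribute tin between C8 and C9, since both alkyne carbons carry an oxygenated chain. The fallback lets a conjugated ester dictate the regiochemistry; it sets out from 5 and returns at stannane 8. n-BuLi then ClCO2Me should give methyl 5-[(tert-butyldimethylsilyl)oxy]pent-2-ynoate F7. Bu3SnH with Pd(PPh3)4 adds syn with tin at the α-carbon to give methyl (2E)-5-[(tert-butyldimethylsilyl)oxy]-2-(tributylstannyl)pent-2-enoate F8. Reduction with i-Bu2AlH (CH2Cl2, −78 °C) gives 8, which is iodinated to 9 as in step 5.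

Further compounds
F1 | step 9 | methyl 4-[(4-methoxybenzyl)oxy]-3-methyl-2-[4-(trimethylsilyl)but-3-yn-1-yl]benzoate | COC(=O)c1ccc(OCc2ccc(OC)cc2)c(C)c1CCC#C[Si](C)(C)C
F2 | step 9 | methyl 2-[(3E,4R)-6-[(tert-butyldimethylsilyl)oxy]-4-hydroxy-3-[(trimethylsilyl)methylidene]hexyl]-4-[(4-methoxybenzyl)oxy]-3-methylbenzoate | COC(=O)c1ccc(OCc2ccc(OC)cc2)c(C)c1CC/C(=C\[Si](C)(C)C)[C@H](O)CCO[Si](C)(C)C(C)(C)C
F3 | step 9 | methyl 2-[(3E,4R)-6-[(tert-butyldimethylsilyl)oxy]-4-[(methoxycarbonyl)oxy]-3-[(trimethylsilyl)methylidene]hexyl]-4-[(4-methoxybenzyl)oxy]-3-methylbenzoate | COC(=O)c1ccc(OCc2ccc(OC)cc2)c(C)c1CC/C(=C\[Si](C)(C)C)[C@H](OC(=O)OC)CCO[Si](C)(C)C(C)(C)C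
F4 | step 9 | methyl 2-[(3E,4R)-6-[(tert-butyldimethylsilyl)oxy]-4-[(methoxycarbonyl)oxy]-3-[(trimethylsilyl)methylidene]hexyl]-4-hydroxy-3-methylbenzoate | COC(=O)c1ccc(O)c(C)c1CC/C(=C\[Si](C)(C)C)[C@H](OC(=O)OC)CCO[Si](C)(C)C(C)(C)C
F5 | step 9 | 17-(trimethylsilyl) derivative of 14, (E)-vinylsilane with silicon cis to C7, C9 and C10 configured as in 14 | CC(C)(C)[Si](C)(C)OCC[C@@H]1/C(=C/[Si](C)(C)C)CCC2=C(C(=O)OC)C=CC(=O)[C@@]12C
F6 | step 12 | 4-desmethyl analogue of 18 (methyl ester with hydrogen on C4, C4 epimers, trans-fused, C1, C5, C9 and C10 as in 18) | CC(C)(C)[Si](C)(C)OCC[C@@H]1C(=C)CC[C@H]2[C@@]1(C)[C@@H](O)CCC2C(=O)OC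
F7 | step 5 | methyl 5-[(tert-butyldimethylsilyl)oxy]pent-2-ynoate | COC(=O)C#CCCO[Si](C)(C)C(C)(C)C
F8 | step 5 | methyl (2E)-5-[(tert-butyldimethylsilyl)oxy]-2-(tributylstannyl)pent-2-enoate | COC(=O)/C(=C\CCO[Si](C)(C)C(C)(C)C)[Sn](CCCC)(CCCC)CCCC
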